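**Retrosynthetic overview**
1. Punaglandin 8 ⇒ (O-desilylation, O-acetylation, cis-semihydrogenation) the C7–C8 aldol adduct. The key disconnection is C7–C8: lithium dienolate of the C12-O-silylated chloroenone plus methyl 7-oxohept-5-ynoate. This sets C7 and C8.
2. Chloroenone ⇒ α,β-epoxy ketone (HCl opening, mesylate elimination) ⇒ cis-1-[(Z)-octenyl]cyclopent-2-ene-1,4-diol (directed epoxidation, oxidation).
3. Diol ⇒ Z-selective Wittig on a β-silyloxy aldehyde ⇒ 1,2-addition of an acetamide enolate to (R)-4-silyloxycyclopentenone. This sets C12.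
4. Ynal ⇒ hex-5-ynoic acid plus formaldehyde.
5. Rings: the five-membered ring is bought with the starting enone and never opened. The only ring made is a transient oxirane (formed in step 6, opened in step 8).

Assumption: (R)-4-(tert-butyldimethylsilyloxy)cyclopent-2-en-1-one (≥98% ee), the bulk prostaglandin building block, counts as a purchasable starting material.
Atom labels C1–C20 follow prostanoid numbering: C1 is the ester carbon, C8–C12 the ring, C13–C20 the octenyl chain.

**Cyclopentenone fragment**

Step 1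
Reactants: 1 (R)-4-(tert-butyldimethylsilyloxy)cyclopent-2-en-1-one; 2 N-methoxy-N-methylacetamide
Product: 4 2-[(1R,4R)-4-(tert-butyldimethylsilyloxy)-1-hydroxycyclopent-2-en-1-yl]-N-methoxy-N-methylacetamide (OH cis to OTBS), via lithium amide enolate 3 (not isolated)
Conditions: 2, LiN(iPr)2 (1.1 equiv), THF, −78 °C, 30 min; then 1, −78 °C, 1 h; AcOH quench at −78 °C
Reagents that add atoms: none
Why: Kinetic 1,2-addition of a hard amide enolate to the ketone (aldol-type addition) outruns conjugate addition and enolisation at −78 °C, and the enolate enters on the ring face opposite the bulky C4 silyloxy group, so the new tertiary carbinol (future C12) has its OH cis to OTBS, the minor epimer being removed by chromatography.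

Step 2
Reactants: 4 hydroxy Weinreb amide
Product: 5 2-[(1R,4R)-4-(tert-butyldimethylsilyloxy)-1-(triethylsilyloxy)cyclopent-2-en-1-yl]-N-methoxy-N-methylacetamide
Conditions: TESOTf, 2,6-lutidine, CH2Cl2, −78 to 0 °C
Reagents that add atoms: triethylsilyl triflate, CC[Si](CC)(CC)OS(=O)(=O)C(F)(F)F
Why: Silyl triflate O-silylation is fast even on a tertiary alcohol, touches no stereocentre, and blocks retro-aldol cleavage in the two basic steps that follow.

Step 3
Reactants: 5 bis-silyl Weinreb amide
Product: 6 2-[(1R,4R)-4-(tert-butyldimethylsilyloxy)-1-(triethylsilyloxy)cyclopent-2-en-1-yl]acetaldehyde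
Conditions: iBu2AlH (1.5 equiv), THF, −78 °C; aq potassium sodium tartrate work-up
Reagents that add atoms: none
Why: Weinreb amide reduction stops reliably at the aldehyde oxidation level, and the silyl ethers and the ring alkene are inert to iBu2AlH at −78 °C.

Step 4
Reactants: 6 aldehyde; 7 hexyltriphenylphosphonium bromide
Product: 9 (1S,4R)-4-(tert-butyldimethylsilyloxy)-1-[(Z)-oct-2-en-1-yl]-1-(triethylsilyloxy)cyclopent-2-ene, via hexylidenetriphenylphosphorane 8 (not isolated)
Conditions: 7, NaN(SiMe3)2, THF, 0 °C; then 6, −78 °C to rt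
Reagents that add atoms: none
Why: Lithium-free Wittig olefination with a non-stabilised ylide is under kinetic control and gives the Z-alkene (about 95:5 or better), and carbonyl addition at −78 °C is faster than α-deprotonation, so the β-silyloxy group is not eliminated.

Step 5
Reactants: 9 bis-silyl ether
Product: 10 (1S,4R)-1-[(Z)-oct-2-en-1-yl]cyclopent-2-ene-1,4-diol (cis-diol)
Conditions: Bu4NF (3 equiv), THF, 0 °C to rt
Reagents that add atoms: none
Why: Fluoride desilylation removes both silyl groups without any selectivity demand and avoids acid, which could ionise the tertiary allylic alcohol.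

Step 6
Reactants: 10 cis-diol
Product: 11 (1R,2S,4R,5R)-2-[(Z)-oct-2-en-1-yl]-6-oxabicyclo[3.1.0]hexane-2,4-diol (oxirane oxygen cis to both hydroxyls)
Conditions: VO(acac)2 (3 mol %), tBuOOH (1.2 equiv, decane), CH2Cl2, 0 °C
Reagents that add atoms: tert-butyl hydroperoxide, CC(C)(C)OO
Why: Vanadium-catalysed hydroxyl-directed epoxidation delivers oxygen syn to the two cis allylic hydroxyls of the ring alkene much faster than to the merely homoallylic side-chain alkene, and the two new stereocentres are temporary.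

Step 7
Reactants: 11 epoxy diol
Product: 12 (1S,4S,5R)-4-hydroxy-4-[(Z)-oct-2-en-1-yl]-6-oxabicyclo[3.1.0]hexan-2-one
Conditions: Dess–Martin periodinane, CH2Cl2, 0 °C to rt
Reagents that add atoms: none
Why: Dess–Martin oxidation converts the only oxidisable (secondary) alcohol under base-free conditions, so the oxirane, the Z-alkene and the tertiary β-hydroxy ketone motif (no retro-aldol, C12 intact) survive.

Step 8
Reactants: 12 epoxy ketone
Product: 13 (2R,3S,4S)-2-chloro-3,4-dihydroxy-4-[(Z)-oct-2-en-1-yl]cyclopentan-1-one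
Conditions: HCl (2 M in Et2O, 1.5 equiv), CH2Cl2, −20 to 0 °C
Reagents that add atoms: hydrogen chloride, Cl
Why: Acid-promoted SN2 opening of the α,β-epoxy ketone takes place with inversion at the carbonyl-activated α-carbon C10, because C11 is neopentyl-like and inductively deactivated, which puts chlorine on the correct carbon.

Step 9
Reactants: 13 chlorohydrin
Product: 15 (4S)-2-chloro-4-hydroxy-4-[(Z)-oct-2-en-1-yl]cyclopent-2-en-1-one, via secondary mesylate 14 (not isolated)
Conditions: MsCl (1.2 equiv), Et3N (3 equiv), CH2Cl2, −20 to 0 °C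
Reagents that add atoms: none
Why: Selective mesylation of the secondary alcohol followed by E1cB elimination through the most acidic proton (C10–H, flanked by C=O and Cl) gives the α-chloroenone, while the tertiary hydroxyl is neither sulfonylated nor a competent leaving group and Et3N is too weak to start a retro-aldol.

Step 10
Reactants: 15 hydroxy chloroenone
Product: 16 (4S)-2-chloro-4-[(Z)-oct-2-en-1-yl]-4-(triethylsilyloxy)cyclopent-2-en-1-one
Conditions: TESOTf, 2,6-lutidine, CH2Cl2, −78 to −20 °C
Reagents that add atoms: triethylsilyl triflate, CC[Si](CC)(CC)OS(=O)(=O)C(F)(F)F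
Why: Silyl triflate O-silylation caps the tertiary alcohol before strong base is used, which rules out retro-aldol racemisation of C12, and the group can later be removed under very mild acidic fluoride conditions.

**Aldehyde fragment**

Step 11
Reactants: 17 hex-5-ynoic acid
Product: 19 7-hydroxyhept-5-ynoic acid, via dilithio hex-5-ynoate 18 (not isolated)
Conditions: nBuLi (2.1 equiv), THF–DMPU, −78 to 0 °C; (CH2O)n, 0 °C to rt; then aq HCl
Reagents that add atoms: paraformaldehyde (reacts as formaldehyde), C=O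
Why: Acetylide hydroxymethylation works on the carboxylate/acetylide dianion because only the acetylide carbon is nucleophilic towards formaldehyde.

Step 12
Reactants: 19 7-hydroxyhept-5-ynoic acid
Product: 20 methyl 7-hydroxyhept-5-ynoate
Conditions: MeOH, cat H2SO4, rt
Reagents that add atoms: methanol, CO
Why: Fischer esterification in a large excess of methanol is driven to the ester and leaves the propargylic alcohol untouched.

Step 13
Reactants: 20 methyl 7-hydroxyhept-5-ynoate
Product: 21 methyl 7-oxohept-5-ynoate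
Conditions: MnO2 (activated, excess), CH2Cl2, rt; filtered and used at once
Reagents that add atoms: none
Why: MnO2 oxidation is selective for the activated propargylic alcohol, stops at the aldehyde, and needs only filtration, which suits a sensitive ynal.

**Coupling and end game**

Step 14
Reactants: 16 silylated chloroenone; 21 methyl 7-oxohept-5-ynoate
Product: 23 methyl (7R)-7-[(1R,2S)-4-chloro-2-[(Z)-oct-2-en-1-yl]-5-oxo-2-(triethylsilyloxy)cyclopent-3-en-1-yl]-7-hydroxyhept-5-ynoate, via lithium dienolate 22 (not isolated)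
Conditions: LiN(iPr)2 (1.1 equiv), THF, −78 °C, 30 min; then 21 (1.3 equiv), −78 °C, 20 min; AcOH quench at −78 °C
Reagents that add atoms: none
Why: In this directed lithium aldol addition only C8 can be deprotonated (C12 is quaternary), the aldehyde is met on the dienolate face anti to the octenyl chain and syn to the effectively smaller silyloxy oxygen (C8 R, the two chains trans), and the ring-locked E(O)-enolate passes through a Zimmerman–Traxler chair to the 7,8-anti aldol with the target geometry at C7 (descriptor R here only because the alkyne outranks C8), the minor 7-epimer being removed by chromatography.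

Step 15
Reactants: 23 propargylic aldol
Product: 24 methyl (5Z,7S)-7-[(1R,2S)-4-chloro-2-[(Z)-oct-2-en-1-yl]-5-oxo-2-(triethylsilyloxy)cyclopent-3-en-1-yl]-7-hydroxyhept-5-enoate
Conditions: H2 (1 atm), Pd/CaCO3 poisoned with Pb(OAc)2 (Lindlar catalyst), quinoline, EtOAc, rt, stopped after 1 equiv H2
Reagents that add atoms: none
Why: Lindlar semihydrogenation adds hydrogen syn to the strongly adsorbed alkyne to give the 5Z-alkene, while the hindered trisubstituted chloroenone and the existing Z-alkene react much more slowly on the poisoned catalyst, and C7 keeps its geometry although its descriptor becomes S.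

Step 16
Reactants: 24 allylic alcohol
Product: 25 methyl (5Z,7S)-7-acetoxy-7-[(1R,2S)-4-chloro-2-[(Z)-oct-2-en-1-yl]-5-oxo-2-(triethylsilyloxy)cyclopent-3-en-1-yl]hept-5-enoate
Conditions: Ac2O, pyridine, CH2Cl2, 0 °C to rt (no DMAP)
Reagents that add atoms: acetic anhydride, CC(=O)OC(C)=O
Why: O-acetylation with retention at C7 uses only the weak base pyridine, so the β-acetoxy ketone is formed without E1cB loss of acetate or epimerisation at C8.

Step 17
Reactants: 25 silylated acetate
Product: 26 punaglandin 8, methyl (5Z,7S)-7-acetoxy-7-[(1R,2S)-4-chloro-2-hydroxy-2-[(Z)-oct-2-en-1-yl]-5-oxocyclopent-3-en-1-yl]hept-5-enoate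
Conditions: HF·pyridine, THF, 0 °C (plastic vessel)
Reagents that add atoms: none
Why: Acidic fluoride desilylation cleaves the triethylsilyl ether under base-free conditions that spare the base-labile β-acetoxy ketone, the methyl ester, both Z-alkenes and all three stereocentres.

**Compound list**
1 | (R)-4-(tert-butyldimethylsilyloxy)cyclopent-2-en-1-one | O=C1C=C[C@H](O[Si](C)(C)C(C)(C)C)C1 | starting material
2 | N-methoxy-N-methylacetamide | CC(=O)N(C)OC | starting material
3 | lithium enolate of N-methoxy-N-methylacetamide | [Li]OC(=C)N(C)OC | intermediate (not isolated)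
4 | 2-[(1R,4R)-4-(tert-butyldimethylsilyloxy)-1-hydroxycyclopent-2-en-1-yl]-N-methoxy-N-methylacetamide | CON(C)C(=O)C[C@@]1(O)C=C[C@H](O[Si](C)(C)C(C)(C)C)C1 | intermediate
5 | 2-[(1R,4R)-4-(tert-butyldimethylsilyloxy)-1-(triethylsilyloxy)cyclopent-2-en-1-yl]-N-methoxy-N-methylacetamide | CON(C)C(=O)C[C@@]1(O[Si](CC)(CC)CC)C=C[C@H](O[Si](C)(C)C(C)(C)C)C1 | intermediate
6 | 2-[(1R,4R)-4-(tert-butyldimethylsilyloxy)-1-(triethylsilyloxy)cyclopent-2-en-1-yl]acetaldehyde | O=CC[C@@]1(O[Si](CC)(CC)CC)C=C[C@H](O[Si](C)(C)C(C)(C)C)C1 | intermediate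
7 | hexyltriphenylphosphonium bromide | CCCCCC[P+](c1ccccc1)(c1ccccc1)c1ccccc1.[Br-] | starting material
8 | hexylidenetriphenylphosphorane | CCCCCC=P(c1ccccc1)(c1ccccc1)c1ccccc1 | intermediate (not isolated)
9 | (1S,4R)-4-(tert-butyldimethylsilyloxy)-1-[(Z)-oct-2-en-1-yl]-1-(triethylsilyloxy)cyclopent-2-ene | CCCCC/C=C\C[C@@]1(O[Si](CC)(CC)CC)C=C[C@H](O[Si](C)(C)C(C)(C)C)C1 | intermediate
10 | (1S,4R)-1-[(Z)-oct-2-en-1-yl]cyclopent-2-ene-1,4-diol | CCCCC/C=C\C[C@@]1(O)C=C[C@H](O)C1 | intermediate
11 | (1R,2S,4R,5R)-2-[(Z)-oct-2-en-1-yl]-6-oxabicyclo[3.1.0]hexane-2,4-diol | CCCCC/C=C\C[C@@]1(O)[C@@H]2O[C@@H]2[C@H](O)C1 | intermediate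
12 | (1S,4S,5R)-4-hydroxy-4-[(Z)-oct-2-en-1-yl]-6-oxabicyclo[3.1.0]hexan-2-one | CCCCC/C=C\C[C@@]1(O)[C@@H]2O[C@@H]2C(=O)C1 | intermediate
13 | (2R,3S,4S)-2-chloro-3,4-dihydroxy-4-[(Z)-oct-2-en-1-yl]cyclopentan-1-one | CCCCC/C=C\C[C@@]1(O)[C@H](O)[C@@H](Cl)C(=O)C1 | intermediate
14 | C11 methanesulfonate of 13 | CCCCC/C=C\C[C@@]1(O)[C@H](OS(C)(=O)=O)[C@@H](Cl)C(=O)C1 | intermediate (not isolated)
15 | (4S)-2-chloro-4-hydroxy-4-[(Z)-oct-2-en-1-yl]cyclopent-2-en-1-one | CCCCC/C=C\C[C@@]1(O)C=C(Cl)C(=O)C1 | intermediate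
16 | (4S)-2-chloro-4-[(Z)-oct-2-en-1-yl]-4-(triethylsilyloxy)cyclopent-2-en-1-one | CCCCC/C=C\C[C@@]1(O[Si](CC)(CC)CC)C=C(Cl)C(=O)C1 | intermediate
17 | hex-5-ynoic acid | C#CCCCC(=O)O | starting material
18 | dilithio hex-5-ynoate (lithium carboxylate, lithium acetylide) | [Li]C#CCCCC(=O)O[Li] | intermediate (not isolated)
19 | 7-hydroxyhept-5-ynoic acid | OCC#CCCCC(=O)O | intermediate
20 | methyl 7-hydroxyhept-5-ynoate | COC(=O)CCCC#CCO | intermediate
21 | methyl 7-oxohept-5-ynoate | COC(=O)CCCC#CC=O | intermediate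
22 | lithium cross-conjugated dienolate of 16 | CCCCC/C=C\C[C@@]1(O[Si](CC)(CC)CC)C=C(Cl)C(O[Li])=C1 | intermediate (not isolated)
23 | methyl (7R)-7-[(1R,2S)-4-chloro-2-[(Z)-oct-2-en-1-yl]-5-oxo-2-(triethylsilyloxy)cyclopent-3-en-1-yl]-7-hydroxyhept-5-ynoate | CCCCC/C=C\C[C@@]1(O[Si](CC)(CC)CC)C=C(Cl)C(=O)[C@@H]1[C@H](C#CCCCC(=O)OC)O | intermediate
24 | methyl (5Z,7S)-7-[(1R,2S)-4-chloro-2-[(Z)-oct-2-en-1-yl]-5-oxo-2-(triethylsilyloxy)cyclopent-3-en-1-yl]-7-hydroxyhept-5-enoate | CCCCC/C=C\C[C@@]1(O[Si](CC)(CC)CC)C=C(Cl)C(=O)[C@@H]1[C@H](/C=C\CCCC(=O)OC)O | intermediate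
25 | methyl (5Z,7S)-7-acetoxy-7-[(1R,2S)-4-chloro-2-[(Z)-oct-2-en-1-yl]-5-oxo-2-(triethylsilyloxy)cyclopent-3-en-1-yl]hept-5-enoate | CCCCC/C=C\C[C@@]1(O[Si](CC)(CC)CC)C=C(Cl)C(=O)[C@@H]1[C@H](/C=C\CCCC(=O)OC)OC(C)=O | intermediate
26 | punaglandin 8 | CCCCC/C=C\C[C@@]1(O)C=C(Cl)C(=O)[C@@H]1[C@H](/C=C\CCCC(=O)OC)OC(C)=O | target

**Totals**
Total step count: 17.
Longest linear sequence: 14 (steps 1–10, then 14–17).

**Three steps most likely to fail**

Risk 1, step 14 (aldol).
- Two stereocentres are set at once. The slim alkynyl group may erode the anti preference, and the basic medium can degrade the ynal or reverse the addition.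
- The fallback sets out from 16. TMSOTf and Et3N in CH2Cl2 at 0 °C give (5S)-3-chloro-5-[(Z)-oct-2-en-1-yl]-5-(triethylsilyloxy)-2-(trimethylsilyloxy)cyclopenta-1,3-diene F1.
- F1 is isolated and then added to 21 with BF3·OEt2 in CH2Cl2 at −78 °C (Mukaiyama aldol, irreversible and base-free).
- Attack is again anti to the octenyl chain, and cyclic enol silanes lean towards the anti adduct in the open transition state. Aqueous work-up brings the sequence back at 23.

Risk 2, step 15 (late semihydrogenation).
- Over-reduction, loss of chlorine or isomerisation of the octenyl alkene would cost advanced material.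
- The fallback sets out from 20 and moves the hydrogenation to the simple fragment. H2 over Pd/CaCO3 poisoned with Pb(OAc)2 with quinoline gives methyl (Z)-7-hydroxyhept-5-enoate F2.
- MnO2 in CH2Cl2 then gives methyl (Z)-7-oxohept-5-enoate F3, which is used at once to avoid Z-to-E drift.
- F3 is added at −78 °C to dienolate 22, made from 16 as in step 14. The bulkier Z-alkenyl group should also sharpen the anti selectivity. This comes back at 24 and bypasses 23.

Risk 3, step 16 (acetylation).
- The β-acetoxy ketone can lose acetic acid to the cross-conjugated dienone during prolonged contact with amine base at 0 °C to rt.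
- The fallback sets out from 16 and 21. The aldol mixture of step 14 is not quenched. Ac2O (3 equiv) is added at −78 °C, the mixture is held below −40 °C, and it is then buffered at pH 7.
- This gives methyl (7R)-7-acetoxy-7-[(1R,2S)-4-chloro-2-[(Z)-oct-2-en-1-yl]-5-oxo-2-(triethylsilyloxy)cyclopent-3-en-1-yl]hept-5-ynoate F4 directly. The 7-epimers are separated at this stage.
- Semihydrogenation of F4 under the conditions of step 15 comes back at 25.

**Further compounds**
F1 | step 14 | (5S)-3-chloro-5-[(Z)-oct-2-en-1-yl]-5-(triethylsilyloxy)-2-(trimethylsilyloxy)cyclopenta-1,3-diene | CCCCC/C=C\C[C@@]1(O[Si](CC)(CC)CC)C=C(Cl)C(O[Si](C)(C)C)=C1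
F2 | step 15 | methyl (Z)-7-hydroxyhept-5-enoate | COC(=O)CCC/C=C\CO
F3 | step 15 | methyl (Z)-7-oxohept-5-enoate | COC(=O)CCC/C=C\C=O
F4 | step 16 | methyl (7R)-7-acetoxy-7-[(1R,2S)-4-chloro-2-[(Z)-oct-2-en-1-yl]-5-oxo-2-(triethylsilyloxy)cyclopent-3-en-1-yl]hept-5-ynoate | CCCCC/C=C\C[C@@]1(O[Si](CC)(CC)CC)C=C(Cl)C(=O)[C@@H]1[C@H](C#CCCCC(=O)OC)OC(C)=O
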